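The tetrahydropyran (O, C8, C9, C11, C12, C13; labdane numbers) is read as the six-membered half of an 8-oxabicyclo[3.2.1]octene: the ring oxygen with its two quaternary neighbours C8 and C13 is a 2,3-dimethylfuran, and C9–C11–C12 is an oxygenated allyl cation. An intramolecular (4+3) cycloaddition then forms C8–C9 and C12–C13 in one operation, closes the cyclohexane (ring B) together with the pyran (ring C), and sets C8, C9, C12 and C13 from the C5/C10 pair. The precursor is an acyclic 2-methoxy enal tethered through C10–C5–C6–C7 to the furan; the etheno bridge is later cut into the C8 methyl and the C13 vinyl group. C5 is set by catalysis, C10 by relay from it.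

Key step: step 10

Remark: atoms carry labdane numbers throughout (C4 = CMe2, C5 = the CH bearing it, C10 = quaternary C with the C20 methyl and C1H2–C2O2H, C3 = the other carboxyl, C8/C13 = the two O-bearing carbons, C17 = methyl on C8, C16 and C14=C15 on C13); compounds 2 and 11 are taken as commercial.

Step 1
Reactants: 1 2,3-dimethylfuran; 2 2-bromoethyl trifluoromethanesulfonate
Product: 4 5-(2-bromoethyl)-2,3-dimethylfuran, via lithiofuran 3 (not isolated)
Conditions: n-BuLi, THF, 0 °C; then 2, −78 °C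
Reagents that add atoms: none
Why: Lithiation at the only free α-position of the furan and SN2 alkylation at the triflate-bearing carbon (much faster than attack at C–Br) should install C7–C6 with the bromide retained.

Step 2
Reactants: 4 5-(2-bromoethyl)-2,3-dimethylfuran; 5 2-methylcyclopent-2-en-1-one
Product: 8 (3S)-3-[2-(4,5-dimethylfuran-2-yl)ethyl]-2,2-dimethylcyclopentan-1-one, via Grignard reagent 6 (not isolated), via magnesium enolate 7 (not isolated)
Conditions: Mg, THF; then 5, Cu(OTf)2 (5 mol%), chiral NHC ligand (from its imidazolinium salt, 6 mol%), Et2O, −30 °C; then MeI, DMPU, −30 °C → rt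
Reagents that add atoms: iodomethane, CI
Why: Copper-catalysed asymmetric conjugate addition of the Grignard reagent to the α-substituted enone should set C5 (S) by catalyst control (ligand enantiomer chosen accordingly), and C-methylation of the magnesium enolate completes the gem-dimethyl carbon C4.

Step 3
Reactants: 8 (3S)-3-[2-(4,5-dimethylfuran-2-yl)ethyl]-2,2-dimethylcyclopentan-1-one
Product: 10 (4S)-4-[2-(4,5-dimethylfuran-2-yl)ethyl]-5,5-dimethylcyclopent-2-en-1-one, via TMS enol ether 9 (not isolated)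
Conditions: LDA, TMSCl, THF, −78 °C; then Pd(OAc)2 (1.05 equiv), MeCN, rt
Reagents that add atoms: none
Why: Only C9 carries α-hydrogens, so enolisation is regiodefined and Saegusa–Ito dehydrogenation should give the C9=C10 enone without touching C5.

Step 4
Reactants: 10 (4S)-4-[2-(4,5-dimethylfuran-2-yl)ethyl]-5,5-dimethylcyclopent-2-en-1-one; 11 tert-butyl[(1-methoxyethenyl)oxy]dimethylsilane
Product: 13 methyl 2-[(5S)-5-[2-(4,5-dimethylfuran-2-yl)ethyl]-4,4-dimethyl-3-oxocyclopent-1-en-1-yl]acetate, via TBS enol ether 12 (not isolated)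
Conditions: LiClO4 (cat.), MeCN, 50 °C; then Pd(OAc)2 (1.05 equiv), MeCN, rt
Reagents that add atoms: none
Why: Mukaiyama–Michael addition of the ketene silyl acetal (silyl transfer, anti to the C5 chain) followed by Saegusa–Ito oxidation of the silyl enol ether should re-form the enone with the acetate arm (C1–C2) on C10; the transient C10 stereocentre is erased.

Step 5
Reactants: 13 methyl 2-[(5S)-5-[2-(4,5-dimethylfuran-2-yl)ethyl]-4,4-dimethyl-3-oxocyclopent-1-en-1-yl]acetate
Product: 14 methyl 2-[(1R,5S)-5-[2-(4,5-dimethylfuran-2-yl)ethyl]-1,4,4-trimethyl-3-[(trimethylsilyl)oxy]cyclopent-2-en-1-yl]acetate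
Conditions: Me2CuLi (from MeLi, CuI), TMSCl, THF, −78 → −40 °C
Reagents that add atoms: lithium dimethylcuprate, [Li+].C[Cu-]C; chlorotrimethylsilane, C[Si](C)(C)Cl
Why: Conjugate addition of the Gilman reagent to the 4-substituted cyclopentenone should occur anti to the C5 chain (substrate control), setting quaternary C10 with the C20 methyl trans and the acetate arm cis to that chain, while TMSCl traps the enolate regiospecifically at C3/C9.

Step 6
Reactants: 14 methyl 2-[(1R,5S)-5-[2-(4,5-dimethylfuran-2-yl)ethyl]-1,4,4-trimethyl-3-[(trimethylsilyl)oxy]cyclopent-2-en-1-yl]acetate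
Product: 16 (3S,4R)-3-[2-(4,5-dimethylfuran-2-yl)ethyl]-4-formyl-6-methoxy-2,2,4-trimethyl-6-oxohexanoic acid, via hydroxy ketone 15 (not isolated)
Conditions: OsO4 (2 mol%), NMO, acetone/H2O, 0 °C; then NaIO4, THF/H2O, rt
Reagents that add atoms: 4-methylmorpholine N-oxide, C[N+]1([O-])CCOCC1; water, O
Why: Osmium-catalysed dihydroxylation of the electron-rich silyl enol ether (faster than attack on the aromatic furan) gives the 2-hydroxy ketone, which periodate should cleave (Lemieux–Johnson-type) to the C3 acid and the C9 aldehyde, opening the cyclopentane to the acyclic C5/C10 pair.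

Step 7
Reactants: 16 (3S,4R)-3-[2-(4,5-dimethylfuran-2-yl)ethyl]-4-formyl-6-methoxy-2,2,4-trimethyl-6-oxohexanoic acid
Product: 17 dimethyl (3S,4R)-3-[2-(4,5-dimethylfuran-2-yl)ethyl]-4-formyl-2,2,4-trimethylhexanedioate
Conditions: TMSCHN2, MeOH/toluene, 0 °C
Reagents that add atoms: (trimethylsilyl)diazomethane, C[Si](C)(C)C=[N+]=[N-]
Why: Methyl esterification of the hindered acid with the diazomethane surrogate; the non-enolisable aldehyde should be inert under these conditions.

Step 8
Reactants: 18 1,1,2,2-tetramethoxyethane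
Product: 19 triphenyl(1,2,2-trimethoxyethyl)phosphonium tetrafluoroborate
Conditions: PPh3, HBF4·OEt2, CH2Cl2, 0 °C → rt
Reagents that add atoms: triphenylphosphine, c1ccc(cc1)P(c1ccccc1)c1ccccc1; tetrafluoroboric acid, [H+].F[B-](F)(F)F
Why: Acid-mediated ionisation of one acetal to the oxocarbenium ion and capture by the phosphine is the standard entry to α-alkoxyalkyl phosphonium salts.

Step 9
Reactants: 17 dimethyl (3S,4R)-3-[2-(4,5-dimethylfuran-2-yl)ethyl]-4-formyl-2,2,4-trimethylhexanedioate; 19 triphenyl(1,2,2-trimethoxyethyl)phosphonium tetrafluoroborate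
Product: 22 dimethyl (3S,4R)-3-[2-(4,5-dimethylfuran-2-yl)ethyl]-4-[(1Z)-2-methoxy-3-oxoprop-1-en-1-yl]-2,2,4-trimethylhexanedioate, via ylide 20 (not isolated), via enol ether acetal 21 (not isolated)
Conditions: KHMDS, THF, −78 °C; then 17, −78 → 0 °C; then aq. oxalic acid, THF, rt
Reagents that add atoms: water, O
Why: Wittig olefination with the reactive α-methoxy ylide attaches C11–C12 to the hindered aldehyde, and mild aqueous acid should hydrolyse only the allylic dimethyl acetal and equilibrate the 2-methoxy enal to the Z isomer (C10 cis to OMe), which avoids A(1,3) strain with the formyl group.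

Step 10
Reactants: 22 dimethyl (3S,4R)-3-[2-(4,5-dimethylfuran-2-yl)ethyl]-4-[(1Z)-2-methoxy-3-oxoprop-1-en-1-yl]-2,2,4-trimethylhexanedioate
Product: 24 tricyclic keto silyl ether (cycloadduct; see list), via silyloxyallyl cation 23 (not isolated)
Conditions: TBSOTf (1.2 equiv), 2,6-di-tert-butyl-4-methylpyridine (0.3 equiv), CH2Cl2, −78 → −40 °C; aq. NaHCO3
Reagents that add atoms: tert-butyldimethylsilyl trifluoromethanesulfonate, CC(C)(C)[Si](C)(C)OS(=O)(=O)C(F)(F)F
Why: O-Silylation of the aldehyde turns the 2-methoxy enal into the 1-silyloxy-2-methoxyallyl cation 23, which adds across C8 and C13 of the tethered furan in a (4+3) cycloaddition, and the resulting C11 methyl oxocarbenium ion collapses to the ketone on work-up. The closest known reaction type is the Lewis-acid-promoted (4+3) cycloaddition of furans with oxyallyl cations from 2-oxygenated enals or silyl enol ether acetals, including intramolecular cases. Ring B closes through the four-atom tether C7–C6–C5–C10 as C8–C9 forms, and ring C closes as the pyranone half of the 8-oxabicyclo[3.2.1]octene (seven-membered carbocycle with oxygen bridge) as C12–C13 forms. C8 and C13 are fixed to each other by the bridge and, relative to C5/C10, by a chair-like tether with CMe2CO2Me equatorial and the C10 methyl axial; C9 follows from the Z cation terminus (C10 syn to OMe) in the compact transition state, which gives the trans B/C fusion, and C12 from the W-shaped cation (OTBS equatorial). The step needs π-facial selectivity on the furan, which the C5 substituent and the cation geometry should secure, and E/Z mixtures of 22 converge because the cation equilibrates about C9–C11. C9 and C12 stay epimerisable next to the C11 ketone, so kinetic cis-fused or axial isomers could be funnelled to 24 with DBU.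

Step 11
Reactants: 24 tricyclic keto silyl ether
Product: 25 C11 alcohol
Conditions: NaBH4, MeOH/THF, 0 °C → rt
Reagents that add atoms: none
Why: Hydride reduction of the α-silyloxy-activated ketone in the presence of the methyl esters; the new C11 stereocentre (either epimer) is removed in step 13.

Step 12
Reactants: 25 C11 alcohol
Product: 26 C11 imidazolyl thiocarbamate
Conditions: 1,1'-thiocarbonyldiimidazole, DMAP, toluene, 90 °C
Reagents that add atoms: 1,1'-thiocarbonyldiimidazole, S=C(n1ccnc1)n1ccnc1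
Why: Thioacylation under neutral conditions avoids an alkoxide and hence 1,2-silyl migration from the neighbouring 12-OTBS group.

Step 13
Reactants: 26 C11 imidazolyl thiocarbamate
Product: 27 11-deoxy cycloadduct
Conditions: Bu3SnH, AIBN, toluene, 100 °C
Reagents that add atoms: none
Why: Barton–McCombie deoxygenation through the secondary C11 radical, which has no favourable cyclisation onto the bridge alkene and no β-fragmentation path.

Step 14
Reactants: 27 11-deoxy cycloadduct
Product: 28 keto aldehyde (C13 acetyl, C8 formyl)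
Conditions: O3, CH2Cl2/MeOH, −78 °C; then Me2S
Reagents that add atoms: ozone, [O-][O+]=O
Why: Ozonolysis of the strained trisubstituted C14=C17 bridge, the only alkene present, should leave C17 as an aldehyde on C8 and C14 as a methyl ketone on C13, already differentiated.

Step 15
Reactants: 28 keto aldehyde
Product: 30 methyl ketone with C17 methyl, via tosylhydrazone 29 (not isolated)
Conditions: TsNHNH2 (1.05 equiv), EtOH, rt; then catecholborane, CHCl3, 0 °C; NaOAc·3H2O, 60 °C
Reagents that add atoms: none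
Why: The aldehyde should form its tosylhydrazone much faster than the hindered tert-alkyl methyl ketone, and Caglioti-type reduction via the alkyldiazene converts C17 into the C8 methyl group.

Step 16
Reactants: 30 methyl ketone with C17 methyl
Product: 31 enol triflate
Conditions: KHMDS, PhNTf2, THF, −78 °C
Reagents that add atoms: N-phenylbis(trifluoromethanesulfonimide), O=S(=O)(N(c1ccccc1)S(=O)(=O)C(F)(F)F)C(F)(F)F
Why: The ketone has α-hydrogens only on C15, so kinetic deprotonation (ketone more acidic than the ester CH2) and O-triflation should give the terminal enol triflate.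

Step 17
Reactants: 31 enol triflate
Product: 32 12-O-TBS dimethyl ester of the target
Conditions: Pd(OAc)2 (5 mol%), PPh3, Bu3N, HCO2H, DMF, 60 °C
Reagents that add atoms: none
Why: Palladium-catalysed formate reduction of the alkenyl triflate (oxidative addition, decarboxylation of the formate, reductive elimination) should deliver the C13 vinyl group.

Step 18
Reactants: 32 12-O-TBS dimethyl ester of the target
Product: 34 target diacid, via diester alcohol 33 (not isolated)
Conditions: TBAF, THF, 45 °C; then LiOH, MeOH/H2O, 70 °C; aq. HCl to pH 4, 0 °C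
Reagents that add atoms: lithium hydroxide, [Li+].[OH-]
Why: Fluoride-mediated desilylation and saponification of both methyl esters, with mild acidification to spare the tertiary allylic ether, should give the diacid without touching any stereocentre.

Compound list (for 24–33 the configuration at C5, C8, C9, C10, C12 and C13 is that of 34, as written in the SMILES)
1 | 2,3-dimethylfuran | Cc1occc1C | starting material
2 | 2-bromoethyl trifluoromethanesulfonate | BrCCOS(=O)(=O)C(F)(F)F | starting material
3 | (4,5-dimethylfuran-2-yl)lithium | [Li]c1cc(C)c(C)o1 | intermediate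
4 | 5-(2-bromoethyl)-2,3-dimethylfuran | Cc1oc(CCBr)cc1C | intermediate
5 | 2-methylcyclopent-2-en-1-one | CC1=CCCC1=O | starting material
6 | [2-(4,5-dimethylfuran-2-yl)ethyl]magnesium bromide | Cc1oc(CC[Mg]Br)cc1C | intermediate
7 | bromomagnesium enolate of (3S)-3-[2-(4,5-dimethylfuran-2-yl)ethyl]-2-methylcyclopentanone | Cc1oc(CC[C@H](C(C)=C2O[Mg]Br)CC2)cc1C | intermediate
8 | (3S)-3-[2-(4,5-dimethylfuran-2-yl)ethyl]-2,2-dimethylcyclopentan-1-one | Cc1oc(CC[C@H](C(C)(C)C2=O)CC2)cc1C | intermediate
9 | {[(4S)-4-[2-(4,5-dimethylfuran-2-yl)ethyl]-5,5-dimethylcyclopent-1-en-1-yl]oxy}trimethylsilane | Cc1oc(CC[C@H](C(C)(C)C2O[Si](C)(C)C)CC=2)cc1C | intermediate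
10 | (4S)-4-[2-(4,5-dimethylfuran-2-yl)ethyl]-5,5-dimethylcyclopent-2-en-1-one | Cc1oc(CC[C@H](C(C)(C)C2=O)C=C2)cc1C | intermediate
11 | tert-butyl[(1-methoxyethenyl)oxy]dimethylsilane | C=C(OC)O[Si](C)(C)C(C)(C)C | starting material
12 | methyl 2-[5-[2-(4,5-dimethylfuran-2-yl)ethyl]-4,4-dimethyl-3-(tert-butyldimethylsilyloxy)cyclopent-2-en-1-yl]acetate, acetate arm trans to the furylethyl chain | Cc1oc(CC[C@H](C(C)(C)C2O[Si](C)(C)C(C)(C)C)[C@H](CC(=O)OC)C=2)cc1C | intermediate
13 | methyl 2-[(5S)-5-[2-(4,5-dimethylfuran-2-yl)ethyl]-4,4-dimethyl-3-oxocyclopent-1-en-1-yl]acetate | Cc1oc(CC[C@H](C(C)(C)C2=O)C(CC(=O)OC)=C2)cc1C | intermediate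
14 | methyl 2-[(1R,5S)-5-[2-(4,5-dimethylfuran-2-yl)ethyl]-1,4,4-trimethyl-3-[(trimethylsilyl)oxy]cyclopent-2-en-1-yl]acetate | Cc1oc(CC[C@H](C(C)(C)C2O[Si](C)(C)C)[C@@](C)(CC(=O)OC)C=2)cc1C | intermediate
15 | methyl 2-[(1R,2S)-2-[2-(4,5-dimethylfuran-2-yl)ethyl]-5-hydroxy-1,3,3-trimethyl-4-oxocyclopentyl]acetate (carbinol epimers) | Cc1oc(CC[C@H](C(C)(C)C2=O)[C@@](C)(CC(=O)OC)C2O)cc1C | intermediate
16 | (3S,4R)-3-[2-(4,5-dimethylfuran-2-yl)ethyl]-4-formyl-6-methoxy-2,2,4-trimethyl-6-oxohexanoic acid | Cc1oc(CC[C@H](C(C)(C)C(=O)O)[C@@](C)(CC(=O)OC)C=O)cc1C | intermediate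
17 | dimethyl (3S,4R)-3-[2-(4,5-dimethylfuran-2-yl)ethyl]-4-formyl-2,2,4-trimethylhexanedioate | Cc1oc(CC[C@H](C(C)(C)C(=O)OC)[C@@](C)(CC(=O)OC)C=O)cc1C | intermediate
18 | 1,1,2,2-tetramethoxyethane | COC(OC)C(OC)OC | starting material
19 | triphenyl(1,2,2-trimethoxyethyl)phosphonium tetrafluoroborate | COC(OC)C(OC)[P+](c1ccccc1)(c1ccccc1)c1ccccc1.F[B-](F)(F)F | intermediate
20 | triphenyl(1,2,2-trimethoxyethylidene)phosphorane | COC(OC)C(OC)=P(c1ccccc1)(c1ccccc1)c1ccccc1 | intermediate
21 | dimethyl (3S,4R)-3-[2-(4,5-dimethylfuran-2-yl)ethyl]-2,2,4-trimethyl-4-(2,3,3-trimethoxyprop-1-en-1-yl)hexanedioate (E/Z mixture) | Cc1oc(CC[C@H](C(C)(C)C(=O)OC)[C@@](C)(CC(=O)OC)C=C(OC)C(OC)OC)cc1C | intermediate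
22 | dimethyl (3S,4R)-3-[2-(4,5-dimethylfuran-2-yl)ethyl]-4-[(1Z)-2-methoxy-3-oxoprop-1-en-1-yl]-2,2,4-trimethylhexanedioate | Cc1oc(CC[C@H](C(C)(C)C(=O)OC)[C@@](C)(CC(=O)OC)/C=C(\OC)C=O)cc1C | intermediate
23 | 1-(tert-butyldimethylsilyloxy)-2-methoxyallyl cation of 22 (O-silylated enal), triflate salt | Cc1oc(CC[C@H](C(C)(C)C(=O)OC)[C@@](C)(CC(=O)OC)/C=C(\OC)C=[O+][Si](C)(C)C(C)(C)C)cc1C.[O-]S(=O)(=O)C(F)(F)F | intermediate
24 | (4+3) cycloadduct: ring B trans-fused to an 8-oxabicyclo[3.2.1]oct-6-en-3-one (O bridge C8–O–C13; C14=C17 etheno bridge with the C15 methyl on C14; C16 methyl on C13; C11 ketone; 12-OTBS equatorial, cis to the bridge; CMe2CO2Me on C5; CH2CO2Me and C20 methyl on C10) | CC(=C3)[C@]1(C)O[C@@]23CC[C@H](C(C)(C)C(=O)OC)[C@@](C)(CC(=O)OC)[C@@H]2C(=O)[C@@H]1O[Si](C)(C)C(C)(C)C | intermediate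
25 | C11 alcohol of 24 (either C11 epimer) | CC(=C3)[C@]1(C)O[C@@]23CC[C@H](C(C)(C)C(=O)OC)[C@@](C)(CC(=O)OC)[C@@H]2C(O)[C@@H]1O[Si](C)(C)C(C)(C)C | intermediate
26 | O-(imidazol-1-ylthiocarbonyl) derivative of 25 at C11 | CC(=C3)[C@]1(C)O[C@@]23CC[C@H](C(C)(C)C(=O)OC)[C@@](C)(CC(=O)OC)[C@@H]2C(OC(=S)n4ccnc4)[C@@H]1O[Si](C)(C)C(C)(C)C | intermediate
27 | 11-deoxy cycloadduct (C11 = CH2, bridge alkene intact) | CC(=C3)[C@]1(C)O[C@@]23CC[C@H](C(C)(C)C(=O)OC)[C@@](C)(CC(=O)OC)[C@@H]2C[C@@H]1O[Si](C)(C)C(C)(C)C | intermediate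
28 | keto aldehyde: tetrahydropyran with acetyl (C14, C15) and methyl (C16) on C13, formyl (C17) on C8, 12-OTBS | CC(=O)[C@]1(C)O[C@@]2(C=O)CC[C@H](C(C)(C)C(=O)OC)[C@@](C)(CC(=O)OC)[C@@H]2C[C@@H]1O[Si](C)(C)C(C)(C)C | intermediate
29 | C17 tosylhydrazone of 28 | CC(=O)[C@]1(C)O[C@@]2(C=NNS(=O)(=O)c3ccc(C)cc3)CC[C@H](C(C)(C)C(=O)OC)[C@@](C)(CC(=O)OC)[C@@H]2C[C@@H]1O[Si](C)(C)C(C)(C)C | intermediate
30 | methyl ketone: as 28 with C17 reduced to the C8 methyl group | CC(=O)[C@]1(C)O[C@@]2(C)CC[C@H](C(C)(C)C(=O)OC)[C@@](C)(CC(=O)OC)[C@@H]2C[C@@H]1O[Si](C)(C)C(C)(C)C | intermediate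
31 | enol triflate of 30 (C14(OTf)=C15H2 on C13) | C=C(OS(=O)(=O)C(F)(F)F)[C@]1(C)O[C@@]2(C)CC[C@H](C(C)(C)C(=O)OC)[C@@](C)(CC(=O)OC)[C@@H]2C[C@@H]1O[Si](C)(C)C(C)(C)C | intermediate
32 | dimethyl ester 12-O-TBS ether of the target | C=C[C@]1(C)O[C@@]2(C)CC[C@H](C(C)(C)C(=O)OC)[C@@](C)(CC(=O)OC)[C@@H]2C[C@@H]1O[Si](C)(C)C(C)(C)C | intermediate
33 | dimethyl ester of the target | C=C[C@]1(C)O[C@@]2(C)CC[C@H](C(C)(C)C(=O)OC)[C@@](C)(CC(=O)OC)[C@@H]2C[C@@H]1O | intermediate
34 | (5S,8S,9S,10R,12S,13S)-8,13-epoxy-12-hydroxy-2,3-secolabd-14-ene-2,3-dioic acid | C=C[C@]1(C)O[C@@]2(C)CC[C@H](C(C)(C)C(=O)O)[C@@](C)(CC(=O)O)[C@@H]2C[C@@H]1O | target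

Total step count: 18. Longest linear sequence: 17 (steps 1–7 and 9–18; step 8 prepares the Wittig salt).

Steps most likely to fail:

Step 10. The Lewis-acid-bound cation may lose π-facial discrimination (attack on the furan face that puts the ring oxygen, not C17, syn to the C10 methyl) or be diverted into Friedel–Crafts alkylation and oligomerisation. The fallback generates the oxyallyl cation without a Lewis acid, by base-induced ionisation of an α-chloro ketone. It sets out from 22: Luche reduction (NaBH4, CeCl3·7H2O, MeOH) should give the allylic alcohol F1, TBSCl/imidazole its silyl ether F2, and NCS in wet THF should chlorinate the enol ether at C9 and hydrolyse it to the α-chloro ketone F3. Et3N in 2,2,2-trifluoroethanol then enolises toward C12, ionises the C9–Cl bond, and the 1-silyloxy oxyallyl cation should close onto the furan to come back to the route at 24.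

Step 2. Enantioface discrimination with the functionalised Grignard reagent may be insufficient, or C-methylation of the magnesium enolate incomplete. The fallback sets C5 by hydride delivery instead of C–C bond formation. It sets out from Grignard reagent 6: addition to commercial 3-ethoxy-2-methylcyclopent-2-en-1-one and acidic work-up (Stork–Danheiser transposition) should give 3-[2-(4,5-dimethylfuran-2-yl)ethyl]-2-methylcyclopent-2-en-1-one F4. CuH-catalysed asymmetric conjugate reduction (CuCl, NaOtBu, p-tol-BINAP, polymethylhydrosiloxane, toluene) followed by methylation of the siloxane-bound enolate in the same flask (MeI, tetrabutylammonium difluorotriphenylsilicate) comes back at 8.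

Step 6. The osmium/periodate system may oxidise the electron-rich trialkylfuran in competition with the silyl enol ether. The fallback hydroxylates an enolate with a reagent that does not attack the furan. It sets out from 14: anhydrous fluoride (tetrabutylammonium difluorotriphenylsilicate, THF, −78 °C) should release the tetrabutylammonium enolate F5, which 2-(phenylsulfonyl)-3-phenyloxaziridine oxidises to hydroxy ketone 15; periodate cleavage as in the main route comes back at 16.

Further compounds
F1 | step 10 | dimethyl (3S,4R)-3-[2-(4,5-dimethylfuran-2-yl)ethyl]-4-[(1Z)-3-hydroxy-2-methoxyprop-1-en-1-yl]-2,2,4-trimethylhexanedioate | Cc1oc(CC[C@H](C(C)(C)C(=O)OC)[C@@](C)(CC(=O)OC)/C=C(\OC)CO)cc1C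
F2 | step 10 | tert-butyldimethylsilyl ether of F1 | Cc1oc(CC[C@H](C(C)(C)C(=O)OC)[C@@](C)(CC(=O)OC)/C=C(\OC)CO[Si](C)(C)C(C)(C)C)cc1C
F3 | step 10 | dimethyl 4-[3-(tert-butyldimethylsilyloxy)-1-chloro-2-oxopropyl]-3-[2-(4,5-dimethylfuran-2-yl)ethyl]-2,2,4-trimethylhexanedioate (C5 and C10 as in 22, chloride epimers) | Cc1oc(CC[C@H](C(C)(C)C(=O)OC)[C@@](C)(CC(=O)OC)C(Cl)C(=O)CO[Si](C)(C)C(C)(C)C)cc1C
F4 | step 2 | 3-[2-(4,5-dimethylfuran-2-yl)ethyl]-2-methylcyclopent-2-en-1-one | Cc1oc(CCC2=C(C)C(=O)CC2)cc1C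
F5 | step 6 | tetrabutylammonium enolate from 14 | Cc1oc(CC[C@H](C(C)(C)C2[O-])[C@@](C)(CC(=O)OC)C=2)cc1C.CCCC[N+](CCCC)(CCCC)CCCC
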